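## Retrosynthetic overview

1. The side-chain CO2H is unmasked last from a CH2NO2 group. The malate ester C–O bond comes from the primary alcohol and (R)-malic acid (made from maleic acid) through its O-trifluoroacetyl anhydride.
2. The γ-lactone acid comes from a 3-substituted cyclopentane-1,2-dione: tartrate/titanium-controlled hydroxylation, then Baeyer–Villiger-type ring expansion (five-membered diketone to six-membered anhydride) and collapse to the γ-lactone. This key step sets the quaternary carbon.
3. The C–C bond next to the ring comes from cyclopentane-1,2-dione and (E)-12-nitrododec-11-en-1-ol by a new nickel-catalysed Michael addition, which sets the CH stereocentre.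
4. The nitroalkene comes from dodec-11-en-1-ol, made from 6-bromohex-1-ene and 6-bromohexan-1-ol by copper-catalysed Grignard coupling.
5. Ring order: the purchased carbocycle is expanded to the anhydride ring, which contracts to the γ-lactone, the only ring of the target (lactone carbon R, side-chain CH S, malate carbon R).

Assumption: the L-tartrate in step 4 is the antipode expected by analogy to deliver the stated face; if a pilot run shows the opposite sense, the mirror-image tartrate is used and nothing else changes. Step 3 is written for the diamine enantiomer that gives (S)-8 in a pilot run.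

## Route

Step 1
Reactants: 1 6-bromohex-1-ene (2.2 equiv); 2 6-bromohexan-1-ol
Product: 4 dodec-11-en-1-ol, via hex-5-enylmagnesium bromide 3 (not isolated)
Conditions: 1, Mg, THF, rt; then 2, Li2CuCl4 (3 mol %), THF, −20 → 0 °C; aq NH4Cl
Reagents that add atoms: none
Why: Copper-catalysed sp3–sp3 Grignard cross-coupling (Kochi type) of a primary alkylmagnesium bromide with a primary bromide; the first equivalent of 3 only deprotonates the hydroxyl of 2, so no protecting group is needed.

Step 2
Reactants: 4 dodec-11-en-1-ol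
Product: 6 (E)-12-nitrododec-11-en-1-ol, via 11-iodo-12-nitrododecan-1-ol 5 (not isolated)
Conditions: AgNO2, iodine, Et2O, 0 °C → rt, dark; then Et3N, 0 °C
Reagents that add atoms: silver nitrite AgNO2, [Ag+].[O-]N=O
Why: Iodonitration–dehydroiodination: nitryl iodide made in the flask adds NO2 to the terminal carbon and iodine to C11, and E1cB loss of HI gives the conjugated nitroalkene as the more stable E isomer, the remote hydroxyl being inert.

Step 3
Reactants: 6 (E)-12-nitrododec-11-en-1-ol; 7 cyclopentane-1,2-dione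
Product: 8 2-hydroxy-3-[(2S)-12-hydroxy-1-nitrododecan-2-yl]cyclopent-2-en-1-one
Conditions: Ni(OAc)2·4H2O (5 mol %), trans-N,N'-dibenzylcyclohexane-1,2-diamine (6 mol %, used as whichever enantiomer delivers (S)-8), i-PrOH, 0 °C → rt
Reagents that add atoms: none
Why: Proposed new method: a chiral diamine complex of divalent nickel acetate is used for the first time with a cyclic 1,2-diketone donor and an unbranched aliphatic nitroalkene — acetate deprotonates the enol of 7 to a maltol-like O,O-chelated nickel enolate whose nucleophilic C3 adds to the nitroalkene held by an N–H···O2N hydrogen bond of the ligand, the chosen enantiomer exposing the Re face of C11 so that the C–C bond and the (S) centre form together; the closest known reaction type is the diamine–nickel-catalysed Michael addition of 1,3-dicarbonyls and α-keto esters to nitroalkenes.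

Step 4
Reactants: 8 2-hydroxy-3-[(2S)-12-hydroxy-1-nitrododecan-2-yl]cyclopent-2-en-1-one
Product: 11 (2R)-2-[(2R)-12-hydroxy-1-nitrododecan-2-yl]-5-oxooxolane-2-carboxylic acid, via hydroxy-dione 9 (not isolated), via cyclic anhydride 10 (not isolated)
Conditions: Ti(OiPr)4 (1.0 equiv), (+)-diethyl L-tartrate (1.6 equiv), t-BuOOH (2.5 equiv), 4 Å MS, CH2Cl2, −20 °C, 60 h; then 1 M HCl
Reagents that add atoms: tert-butyl hydroperoxide, CC(C)(C)OO
Why: Titanium–tartrate oxidation of a 3-substituted cyclopentane-1,2-dione enol (known for 3-alkyl cases): tartrate-controlled oxygen transfer to the Re face of the enol carbon C3 sets the quaternary (R) centre in 9, a second hydroperoxide adds to the C2 carbonyl and a 1,2-acyl shift from carbon to oxygen (Baeyer–Villiger-type ring expansion) gives anhydride 10, whose tertiary hydroxyl attacks the distal carbonyl to give the γ-lactone acid, the neighbouring CH centre not being touched.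

Step 5
Reactants: 12 maleic acid
Product: 13 (R)-malic acid
Conditions: maleate hydratase (permeabilised Pseudomonas pseudoalcaligenes cells), Tris buffer pH 8, 30 °C; then H+ ion-exchange resin
Reagents that add atoms: water, O
Why: Enzymatic hydration of maleate by maleate hydratase gives only the D-(R)-enantiomer, a known biocatalytic alkene hydration.

Step 6
Reactants: 13 (R)-malic acid (1.5 equiv); 11 (2R)-2-[(2R)-12-hydroxy-1-nitrododecan-2-yl]-5-oxooxolane-2-carboxylic acid
Product: 16 (3R)-4-({(11R)-11-[(2R)-2-carboxy-5-oxooxolan-2-yl]-12-nitrododecyl}oxy)-3-hydroxy-4-oxobutanoic acid, via anhydride trifluoroacetate 14 (not isolated), via ester trifluoroacetate 15 (not isolated)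
Conditions: 13, (CF3CO)2O, 0 °C → rt, evaporate; then 11, THF, 0 °C → rt; then H2O–THF, rt
Reagents that add atoms: none
Why: Regioselective anhydride alcoholysis (the known route to malic acid 1-monoesters): the primary alcohol opens 14 at the carbonyl next to the CH–OCOCF3 carbon, the more electrophilic one, without touching the stereocentre, the trifluoroacetate is hydrolysed on aqueous work-up, and the hindered tertiary CO2H of 11 is not activated.

Step 7
Reactants: 16 (3R)-4-({(11R)-11-[(2R)-2-carboxy-5-oxooxolan-2-yl]-12-nitrododecyl}oxy)-3-hydroxy-4-oxobutanoic acid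
Product: 18 (2R)-2-[(1S)-1-carboxy-11-{[(2R)-3-carboxy-2-hydroxypropanoyl]oxy}undecyl]-5-oxooxolane-2-carboxylic acid, via nitrolic acid 17 (not isolated)
Conditions: NaNO2 (3 equiv), AcOH (10 equiv), DMSO, 35 °C; then 1 M HCl, EtOAc; C18 chromatography
Reagents that add atoms: sodium nitrite, [Na+].[O-]N=O; water, O
Why: Nef-type nitrosative oxidation of a primary nitro group to the carboxylic acid under weakly acidic conditions, which do not enolise the adjacent CH centre (configuration retained; the descriptor changes from R to S only through priorities) and leave the lactone, ester and α-hydroxy ester intact.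

## Compound list

1 | 6-bromohex-1-ene | C=CCCCCBr | starting material
2 | 6-bromohexan-1-ol | OCCCCCCBr | starting material
3 | hex-5-enylmagnesium bromide | C=CCCCC[Mg]Br | intermediate
4 | dodec-11-en-1-ol | OCCCCCCCCCCC=C | intermediate
5 | 11-iodo-12-nitrododecan-1-ol (racemic) | OCCCCCCCCCCC(I)C[N+](=O)[O-] | intermediate
6 | (E)-12-nitrododec-11-en-1-ol | OCCCCCCCCCC/C=C/[N+](=O)[O-] | intermediate
7 | cyclopentane-1,2-dione | O=C1CCCC1=O | starting material
8 | 2-hydroxy-3-[(2S)-12-hydroxy-1-nitrododecan-2-yl]cyclopent-2-en-1-one | OCCCCCCCCCC[C@H](C[N+](=O)[O-])C1=C(O)C(=O)CC1 | intermediate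
9 | (3R)-3-hydroxy-3-[(2R)-12-hydroxy-1-nitrododecan-2-yl]cyclopentane-1,2-dione | OCCCCCCCCCC[C@H](C[N+](=O)[O-])[C@]1(O)CCC(=O)C1=O | intermediate
10 | (3R)-3-hydroxy-3-[(2R)-12-hydroxy-1-nitrododecan-2-yl]oxane-2,6-dione | OCCCCCCCCCC[C@H](C[N+](=O)[O-])[C@]1(O)CCC(=O)OC1=O | intermediate
11 | (2R)-2-[(2R)-12-hydroxy-1-nitrododecan-2-yl]-5-oxooxolane-2-carboxylic acid | OCCCCCCCCCC[C@H](C[N+](=O)[O-])[C@@]1(C(=O)O)CCC(=O)O1 | intermediate
12 | maleic acid | OC(=O)/C=C\C(=O)O | starting material
13 | (R)-malic acid | OC(=O)C[C@@H](O)C(=O)O | intermediate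
14 | (3R)-2,5-dioxooxolan-3-yl trifluoroacetate | O=C1C[C@@H](OC(=O)C(F)(F)F)C(=O)O1 | intermediate
15 | (3R)-4-({(11R)-11-[(2R)-2-carboxy-5-oxooxolan-2-yl]-12-nitrododecyl}oxy)-4-oxo-3-(trifluoroacetoxy)butanoic acid | OC(=O)C[C@@H](OC(=O)C(F)(F)F)C(=O)OCCCCCCCCCC[C@H](C[N+](=O)[O-])[C@@]1(C(=O)O)CCC(=O)O1 | intermediate
16 | (3R)-4-({(11R)-11-[(2R)-2-carboxy-5-oxooxolan-2-yl]-12-nitrododecyl}oxy)-3-hydroxy-4-oxobutanoic acid | OC(=O)C[C@@H](O)C(=O)OCCCCCCCCCC[C@H](C[N+](=O)[O-])[C@@]1(C(=O)O)CCC(=O)O1 | intermediate
17 | (3R)-4-({(11R)-11-[(2R)-2-carboxy-5-oxooxolan-2-yl]-12-(hydroxyimino)-12-nitrododecyl}oxy)-3-hydroxy-4-oxobutanoic acid | OC(=O)C[C@@H](O)C(=O)OCCCCCCCCCC[C@H](C(=NO)[N+](=O)[O-])[C@@]1(C(=O)O)CCC(=O)O1 | intermediate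
18 | (2R)-2-[(1S)-1-carboxy-11-{[(2R)-3-carboxy-2-hydroxypropanoyl]oxy}undecyl]-5-oxooxolane-2-carboxylic acid | O=C(O)C[C@@H](O)C(=O)OCCCCCCCCCC[C@H](C(=O)O)[C@@]1(C(=O)O)CCC(=O)O1 | target

## Step count and risks

Total steps: 7. Longest linear sequence: 6 (steps 1, 2, 3, 4, 6, 7); step 5 is a one-step side branch.

Three steps most likely to fail:

1) Step 3, the proposed new Michael addition. The chelating dione and its product may bind nickel too strongly, giving slow turnover or low ee, and the facial sense is untested. Fallback with known chemistry: from 6 and 7, plain amine catalysis (Et3N 10 mol %, CH2Cl2, rt) gives racemic 2-hydroxy-3-(12-hydroxy-1-nitrododecan-2-yl)cyclopent-2-en-1-one F3. Under the step 4 conditions the tartrate fixes the ring carbon in both enantiomers, so besides 9, 10 and 11 the side-chain epimers form: (3R)-3-hydroxy-3-[(2S)-12-hydroxy-1-nitrododecan-2-yl]cyclopentane-1,2-dione F4, (3R)-3-hydroxy-3-[(2S)-12-hydroxy-1-nitrododecan-2-yl]oxane-2,6-dione F5 and (2R)-2-[(2S)-12-hydroxy-1-nitrododecan-2-yl]-5-oxooxolane-2-carboxylic acid F6. Compound 11 is separated from F6 by chromatography or salt crystallisation, and the route resumes at 11. Stereocontrol at the CH centre is thus traded for a diastereomer separation.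

2) Step 4, the oxidative ring expansion. The existing CH centre may be mismatched with the tartrate, the free hydroxyl or a titanium nitronate may disturb the complex, and the reaction may stop at 9. Fallback: from 8, a metal-free two-stage sequence under substrate control. Dimethyldioxirane (acetone, −40 °C) hydroxylates the enol to 9 together with (3S)-3-hydroxy-3-[(2R)-12-hydroxy-1-nitrododecan-2-yl]cyclopentane-1,2-dione F7. Then 30% H2O2 in HCO2H effects the Baeyer–Villiger-type expansion to 10 and (3S)-3-hydroxy-3-[(2R)-12-hydroxy-1-nitrododecan-2-yl]oxane-2,6-dione F8, which collapse to 11 and (2S)-2-[(2R)-12-hydroxy-1-nitrododecan-2-yl]-5-oxooxolane-2-carboxylic acid F9. Separation of 11 from F9 brings the route back at 11.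

3) Step 2, nitration of the hydroxy-alkene. Yields are moderate, E/Z mixtures are possible and the free alcohol may be attacked. Fallback: from 4, ozonolysis (O3, CH2Cl2–MeOH, −78 °C; Me2S) gives 11-hydroxyundecanal F1. Henry addition of nitromethane (piperidine, 4 Å MS, toluene, reflux) gives 12-nitrododecane-1,11-diol F2, which dehydrates under the same conditions to the E nitroalkene, and the route resumes at 6.

## Further compounds

F1 | step 2 | 11-hydroxyundecanal | OCCCCCCCCCCC=O
F2 | step 2 | 12-nitrododecane-1,11-diol | OCCCCCCCCCCC(O)C[N+](=O)[O-]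
F3 | step 3 | racemic 2-hydroxy-3-(12-hydroxy-1-nitrododecan-2-yl)cyclopent-2-en-1-one | OCCCCCCCCCCC(C[N+](=O)[O-])C1=C(O)C(=O)CC1
F4 | step 3 | (3R)-3-hydroxy-3-[(2S)-12-hydroxy-1-nitrododecan-2-yl]cyclopentane-1,2-dione | OCCCCCCCCCC[C@@H](C[N+](=O)[O-])[C@]1(O)CCC(=O)C1=O
F5 | step 3 | (3R)-3-hydroxy-3-[(2S)-12-hydroxy-1-nitrododecan-2-yl]oxane-2,6-dione | OCCCCCCCCCC[C@@H](C[N+](=O)[O-])[C@]1(O)CCC(=O)OC1=O
F6 | step 3 | (2R)-2-[(2S)-12-hydroxy-1-nitrododecan-2-yl]-5-oxooxolane-2-carboxylic acid | OCCCCCCCCCC[C@@H](C[N+](=O)[O-])[C@@]1(C(=O)O)CCC(=O)O1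
F7 | step 4 | (3S)-3-hydroxy-3-[(2R)-12-hydroxy-1-nitrododecan-2-yl]cyclopentane-1,2-dione | OCCCCCCCCCC[C@H](C[N+](=O)[O-])[C@@]1(O)CCC(=O)C1=O
F8 | step 4 | (3S)-3-hydroxy-3-[(2R)-12-hydroxy-1-nitrododecan-2-yl]oxane-2,6-dione | OCCCCCCCCCC[C@H](C[N+](=O)[O-])[C@@]1(O)CCC(=O)OC1=O
F9 | step 4 | (2S)-2-[(2R)-12-hydroxy-1-nitrododecan-2-yl]-5-oxooxolane-2-carboxylic acid | OCCCCCCCCCC[C@H](C[N+](=O)[O-])[C@]1(C(=O)O)CCC(=O)O1
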